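**Retrosynthetic overview**

1. Feature: ring C reads O1–C2(H)(aryl)–C3(H)(OH)–C4(=O)–C4a. C3 and C4 are the two oxidised carbons of a former C3=C4 alkene in a (2S)-2-aryl-2H-chromene, and that alkene is a metathesis bond between a C4a vinyl group and an O1-bound 1-arylallyl group whose branched carbon is C2.
2. Target 16 ⇐ Stille prenylation of a C8 iodide ⇐ BCl3 release of 5-OH and 3'-OH ⇐ benzylic oxidation at C4 ⇐ OsO4 cis-dihydroxylation anti to the C2 aryl group (sets C3).
3. Chromene 11 ⇐ ring-closing metathesis (C3=C4) of (S)-ether 10 ⇐ iridium-catalysed asymmetric allylic etherification (sets C2) of vinylphenol 3 with cinnamyl carbonate 8.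
4. 3 ⇐ 2-hydroxy-4,6-dimethoxybenzaldehyde (iodination, Wittig); 8 ⇐ isovanillin (isopropyl ether, Horner–Wadsworth–Emmons, reduction, carbonate).
5. Ring order: rings A and B are bought; ring C is the only ring made (step 8).

Key step: step 8

Remark on the design: a prenyl alkene at C8 would be dihydroxylated by OsO4 at least as fast as the cis-disubstituted C3=C4 bond and would add HCl under BCl3, so C8 carries iodine through steps 7 to 11 and the prenyl group is coupled on last; the B-ring phenol is an isopropyl ether, which BCl3 removes together with the chelated 5-O-methyl group.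

Assumption: the (Sa,S,S) phosphoramidite is taken to give the (S)-ether, the usual sense of this catalyst family with aryl-substituted allyl carbonates (the antipodal ligand would be used otherwise); stannane 15 is taken as commercially available.

**Route**

Step 1
Reactants: 1 2-hydroxy-4,6-dimethoxybenzaldehyde
Product: 2 2-hydroxy-3-iodo-4,6-dimethoxybenzaldehyde
Conditions: NIS (1.0 equiv), CF3CO2H (cat.), MeCN, 0 °C → rt
Reagents that add atoms: N-iodosuccinimide, O=C1CCC(=O)N1I
Why: Electrophilic aromatic iodination (SEAr); C3, ortho to the hydrogen-bonded hydroxyl, is less hindered than C5 between two methoxy groups, so substitution should go to C3, and one equivalent of NIS avoids the diiodide.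

Step 2
Reactants: 2 2-hydroxy-3-iodo-4,6-dimethoxybenzaldehyde
Product: 3 2-ethenyl-6-iodo-3,5-dimethoxyphenol
Conditions: Ph3PCH3Br (2.5 equiv), KOt-Bu (2.5 equiv), THF, 0 °C → rt; aq. NH4Cl
Reagents that add atoms: methyltriphenylphosphonium bromide, C[P+](c1ccccc1)(c1ccccc1)c1ccccc1.[Br-]
Why: Wittig methylenation through an oxaphosphetane, with excess ylide because the first equivalent is consumed by the acidic phenol; the aryl iodide and the methyl ethers are inert to the ylide.

Step 3
Reactants: 4 isovanillin (3-hydroxy-4-methoxybenzaldehyde)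
Product: 5 4-methoxy-3-(propan-2-yloxy)benzaldehyde
Conditions: i-PrBr, K2CO3, DMF, 70 °C
Reagents that add atoms: 2-bromopropane, CC(C)Br
Why: Williamson ether synthesis on the only phenol; the isopropyl ether survives every later step and is cleaved by BCl3 in step 11.

Step 4
Reactants: 5 4-methoxy-3-(propan-2-yloxy)benzaldehyde
Product: 6 ethyl (E)-3-[4-methoxy-3-(propan-2-yloxy)phenyl]prop-2-enoate
Conditions: (EtO)2P(O)CH2CO2Et, NaH, THF, 0 °C → rt
Reagents that add atoms: triethyl phosphonoacetate, CCOC(=O)CP(=O)(OCC)OCC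
Why: Horner–Wadsworth–Emmons olefination with a stabilised phosphonate anion, which should give the (E)-cinnamate needed for a linear (E)-allyl electrophile.

Step 5
Reactants: 6 ethyl (E)-3-[4-methoxy-3-(propan-2-yloxy)phenyl]prop-2-enoate
Product: 7 (E)-3-[4-methoxy-3-(propan-2-yloxy)phenyl]prop-2-en-1-ol
Conditions: i-Bu2AlH (2.2 equiv), CH2Cl2, −78 → 0 °C
Reagents that add atoms: none
Why: 1,2-Reduction of the α,β-unsaturated ester by the aluminium hydride gives the allylic alcohol without touching the alkene.

Step 6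
Reactants: 7 (E)-3-[4-methoxy-3-(propan-2-yloxy)phenyl]prop-2-en-1-ol
Product: 8 (E)-3-[4-methoxy-3-(propan-2-yloxy)phenyl]prop-2-en-1-yl methyl carbonate
Conditions: ClCO2Me, pyridine, CH2Cl2, 0 °C
Reagents that add atoms: methyl chloroformate, COC(Cl)=O
Why: O-Acylation of the primary allylic alcohol with a chloroformate gives the linear carbonate, the standard leaving group for iridium allyl chemistry.

Step 7
Reactants: 3 2-ethenyl-6-iodo-3,5-dimethoxyphenol; 8 (E)-3-[4-methoxy-3-(propan-2-yloxy)phenyl]prop-2-en-1-yl methyl carbonate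
Product: 10 2-ethenyl-6-iodo-3,5-dimethoxyphenyl (1S)-1-[4-methoxy-3-(propan-2-yloxy)phenyl]prop-2-en-1-yl ether, via sodium phenolate 9 (not isolated)
Conditions: 3, NaH, THF, 0 °C; then 8, [Ir(cod)Cl]2 (2 mol%), (Sa,S,S)-O,O'-(1,1'-binaphthyl-2,2'-diyl)-N,N-bis(1-phenylethyl)phosphoramidite (4 mol%, pre-activated with n-PrNH2), THF, rt
Reagents that add atoms: sodium hydride, [Na+].[H-] (gives the sodium of 9; no atom of it stays in 10)
Why: Iridium-catalysed asymmetric allylic etherification: the cyclometalated iridium phosphoramidite ionises 8 and the phenolate attacks the aryl-bearing allyl terminus on the face fixed by the ligand, giving the branched (S)-ether and setting the future C2; the vinylphenolate is used instead of the more stabilised formylphenolate so that the product ether re-ionises less readily.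

Step 8
Reactants: 10 2-ethenyl-6-iodo-3,5-dimethoxyphenyl (1S)-1-[4-methoxy-3-(propan-2-yloxy)phenyl]prop-2-en-1-yl ether
Product: 11 (2S)-8-iodo-5,7-dimethoxy-2-[4-methoxy-3-(propan-2-yloxy)phenyl]-2H-chromene
Conditions: second-generation Grubbs catalyst (H2IMes)(PCy3)Cl2Ru=CHPh (5 mol%), degassed CH2Cl2 (0.005 M), 40 °C, dark
Reagents that add atoms: none
Why: Ring-closing olefin metathesis (Chauvin mechanism): the ruthenium benzylidene first exchanges onto the unhindered terminal CH=CH2 of the 1-arylallyl group, the new alkylidene adds across the C4a vinyl group to a ruthenacyclobutane, and cycloreversion releases ethene and forms C3=C4. The closest known reaction type is the ring-closing metathesis of allyl 2-vinylphenyl ethers to 2H-chromenes. Ring C closes as a six-membered ring with both carbons of the new alkene inside the ring, and high dilution favours this over intermolecular metathesis. No stereocentre is formed; C2, set in step 7, has no bond broken and keeps its configuration as long as ruthenium hydride formation (allyl to enol ether migration) is suppressed by a short reaction time in degassed solvent. The selectivity needed is ring closure over dimerisation and double-bond migration, and it is secured because 10 holds only two alkenes, both monosubstituted and joined through O1, with iodine and not an alkene at C8. Loss of ethene makes the closure irreversible.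

Step 9
Reactants: 11 (2S)-8-iodo-5,7-dimethoxy-2-[4-methoxy-3-(propan-2-yloxy)phenyl]-2H-chromene
Product: 12 (2R,3S,4S)-8-iodo-5,7-dimethoxy-2-[4-methoxy-3-(propan-2-yloxy)phenyl]-3,4-dihydro-2H-chromene-3,4-diol (2,3-trans-3,4-cis)
Conditions: OsO4 (5 mol%), NMO (1.5 equiv), acetone/H2O, 0 °C → rt
Reagents that add atoms: N-methylmorpholine N-oxide, C[N+]1([O-])CCOCC1; water, O; osmium tetroxide (catalytic oxygen carrier), O=[Os](=O)(=O)=O
Why: Catalytic OsO4 cis-dihydroxylation of the only alkene present; the reagent should add to the face of C3=C4 opposite the C2 aryl group, so O3 ends trans to the aryl group (3S) and O4 cis to O3 (4S).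

Step 10
Reactants: 12 (2R,3S,4S)-8-iodo-5,7-dimethoxy-2-[4-methoxy-3-(propan-2-yloxy)phenyl]-3,4-dihydro-2H-chromene-3,4-diol
Product: 13 (2R,3R)-3-hydroxy-8-iodo-5,7-dimethoxy-2-[4-methoxy-3-(propan-2-yloxy)phenyl]-2,3-dihydro-4H-chromen-4-one
Conditions: DDQ (1.1 equiv), 1,4-dioxane, rt
Reagents that add atoms: none
Why: DDQ oxidation of an electron-rich benzylic alcohol by hydride abstraction; the C4–H hydride is stabilised by the 2,4,6-trioxygenated ring A and should leave far faster than the non-benzylic C3–H, so only C4 becomes a ketone and C3 keeps its configuration, trans (2R,3R) to the aryl group.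

Step 11
Reactants: 13 (2R,3R)-3-hydroxy-8-iodo-5,7-dimethoxy-2-[4-methoxy-3-(propan-2-yloxy)phenyl]-2,3-dihydro-4H-chromen-4-one
Product: 14 (2R,3R)-3,5-dihydroxy-2-(3-hydroxy-4-methoxyphenyl)-8-iodo-7-methoxy-2,3-dihydro-4H-chromen-4-one
Conditions: BCl3 (4 equiv), CH2Cl2, −78 → 0 °C; then MeOH/H2O
Reagents that add atoms: none
Why: Lewis-acid ether cleavage with BCl3: boron chelates the C4 carbonyl and the peri 5-methoxy oxygen so that chloride removes that methyl group, the secondary isopropyl ether is cleaved through its easier C–O ionisation, and the unactivated 7- and 4'-methyl ethers should stay at 0 °C; any reversible opening at O1–C2 would return to the more stable 2,3-trans ring because C3 is untouched.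

Step 12
Reactants: 14 (2R,3R)-3,5-dihydroxy-2-(3-hydroxy-4-methoxyphenyl)-8-iodo-7-methoxy-2,3-dihydro-4H-chromen-4-one; 15 tributyl(3-methylbut-2-en-1-yl)stannane
Product: 16 (2R,3R)-3,5-dihydroxy-2-(3-hydroxy-4-methoxyphenyl)-7-methoxy-8-(3-methylbut-2-en-1-yl)-2,3-dihydro-4H-chromen-4-one (target, CNP0302743.1)
Conditions: 15 (2 equiv), Pd(PPh3)4 (10 mol%), degassed DMF, 80 °C
Reagents that add atoms: none
Why: Stille coupling: zerovalent palladium inserts into the C8–I bond, the prenyl group is transferred from tin, and reductive elimination at the unsubstituted CH2 terminus should give the linear prenyl group under neutral conditions that leave the free phenols, the base-sensitive 3-hydroxy ketone and both stereocentres alone.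

**Compound list**

1 | 2-hydroxy-4,6-dimethoxybenzaldehyde | COc1cc(O)c(C=O)c(OC)c1 | starting material
2 | 2-hydroxy-3-iodo-4,6-dimethoxybenzaldehyde | O=Cc1c(O)c(I)c(OC)cc1OC | intermediate
3 | 2-ethenyl-6-iodo-3,5-dimethoxyphenol | C=Cc1c(O)c(I)c(OC)cc1OC | intermediate
4 | isovanillin (3-hydroxy-4-methoxybenzaldehyde) | COc1ccc(C=O)cc1O | starting material
5 | 4-methoxy-3-(propan-2-yloxy)benzaldehyde | COc1ccc(C=O)cc1OC(C)C | intermediate
6 | ethyl (E)-3-[4-methoxy-3-(propan-2-yloxy)phenyl]prop-2-enoate | CCOC(=O)/C=C/c1ccc(OC)c(OC(C)C)c1 | intermediate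
7 | (E)-3-[4-methoxy-3-(propan-2-yloxy)phenyl]prop-2-en-1-ol | OC/C=C/c1ccc(OC)c(OC(C)C)c1 | intermediate
8 | (E)-3-[4-methoxy-3-(propan-2-yloxy)phenyl]prop-2-en-1-yl methyl carbonate | COC(=O)OC/C=C/c1ccc(OC)c(OC(C)C)c1 | intermediate
9 | sodium 2-ethenyl-6-iodo-3,5-dimethoxyphenolate | [Na+].[O-]c1c(C=C)c(OC)cc(OC)c1I | intermediate
10 | 2-ethenyl-6-iodo-3,5-dimethoxyphenyl (1S)-1-[4-methoxy-3-(propan-2-yloxy)phenyl]prop-2-en-1-yl ether | COc1ccc([C@@H](Oc2c(C=C)c(OC)cc(OC)c2I)C=C)cc1OC(C)C | intermediate
11 | (2S)-8-iodo-5,7-dimethoxy-2-[4-methoxy-3-(propan-2-yloxy)phenyl]-2H-chromene | COc1ccc([C@H]2Oc3c(I)c(OC)cc(OC)c3C=C2)cc1OC(C)C | intermediate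
12 | (2R,3S,4S)-8-iodo-5,7-dimethoxy-2-[4-methoxy-3-(propan-2-yloxy)phenyl]-3,4-dihydro-2H-chromene-3,4-diol | COc1ccc([C@H]2Oc3c(I)c(OC)cc(OC)c3[C@H](O)[C@@H]2O)cc1OC(C)C | intermediate
13 | (2R,3R)-3-hydroxy-8-iodo-5,7-dimethoxy-2-[4-methoxy-3-(propan-2-yloxy)phenyl]-2,3-dihydro-4H-chromen-4-one | COc1ccc([C@H]2Oc3c(I)c(OC)cc(OC)c3C(=O)[C@@H]2O)cc1OC(C)C | intermediate
14 | (2R,3R)-3,5-dihydroxy-2-(3-hydroxy-4-methoxyphenyl)-8-iodo-7-methoxy-2,3-dihydro-4H-chromen-4-one | COc1ccc([C@H]2Oc3c(I)c(OC)cc(O)c3C(=O)[C@@H]2O)cc1O | intermediate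
15 | tributyl(3-methylbut-2-en-1-yl)stannane | CC(C)=CC[Sn](CCCC)(CCCC)CCCC | starting material
16 | (2R,3R)-3,5-dihydroxy-2-(3-hydroxy-4-methoxyphenyl)-7-methoxy-8-(3-methylbut-2-en-1-yl)-2,3-dihydro-4H-chromen-4-one | COc1ccc([C@H]2Oc3c(CC=C(C)C)c(OC)cc(O)c3C(=O)[C@@H]2O)cc1O | target

**Step count and risks**

Total step count: 12. Longest linear sequence: 10 steps (isovanillin 4 → 16, steps 3 to 12); the ring A branch (steps 1 and 2) joins at step 7.

Steps most likely to fail:

1. Step 7. The phenolate is flanked by iodine and a vinyl group and may substitute slowly. The branched ether, with an electron-rich aryl group at the allylic carbon, may also re-ionise on iridium, which would erode the enantiomeric purity and drift the product towards the linear cinnamyl ether. Fallback, setting out from aldehyde 5 (with phenol 3 unchanged) and coming back at 10: addition of CH2=CHMgBr to 5 (THF, −78 °C) should give racemic 1-[4-methoxy-3-(propan-2-yloxy)phenyl]prop-2-en-1-ol F1. Kinetic resolution with Candida antarctica lipase B and vinyl acetate should leave (1S)-1-[4-methoxy-3-(propan-2-yloxy)phenyl]prop-2-en-1-ol F2 and remove the other enantiomer as (1R)-1-[4-methoxy-3-(propan-2-yloxy)phenyl]prop-2-en-1-yl acetate F3. F2 with ClCO2Me/pyridine should give methyl (1S)-1-[4-methoxy-3-(propan-2-yloxy)phenyl]prop-2-en-1-yl carbonate F4. Enantiospecific rhodium-catalysed allylic etherification of F4 (RhCl(PPh3)3 modified with P(OMe)3, phenolate 9 made from 3 with NaN(SiMe3)2, THF, 0 °C → rt) should then deliver 10 with net retention through a configurationally stable rhodium enyl, a reaction type that accepts ortho-substituted phenolates.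

2. Step 12. Reductive loss of iodine at the hindered, electron-rich C8 position and bond formation at the tertiary terminus of the allyl unit (reverse prenylation) may compete with the linear coupling. Fallback, setting out from 14 and coming back at 16: Stille coupling with allyltributylstannane (Pd(PPh3)4, DMF, 80 °C), which has no regiochemical ambiguity, should give (2R,3R)-3,5-dihydroxy-2-(3-hydroxy-4-methoxyphenyl)-7-methoxy-8-(prop-2-en-1-yl)-2,3-dihydro-4H-chromen-4-one F5. Cross-metathesis of F5 with excess 2-methylbut-2-ene (second-generation Grubbs catalyst (H2IMes)(PCy3)Cl2Ru=CHPh, CH2Cl2, 40 °C) should convert the allyl group into the prenyl group of 16.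

3. Step 10. Hydride abstraction at C2–H (benzylic to the dialkoxyphenyl ring and next to O1) may compete with that at C4–H and lead to over-oxidation of ring C, and the acidic hydroquinone may ionise the C4 alcohol. Fallback, setting out from 12 and coming back at 13: silylation of the less hindered 3-OH (TBSOTf, 2,6-lutidine, CH2Cl2, −78 °C; the 4-OH is crowded by the peri 5-methoxy group) should give (2R,3S,4S)-3-[(tert-butyldimethylsilyl)oxy]-8-iodo-5,7-dimethoxy-2-[4-methoxy-3-(propan-2-yloxy)phenyl]-3,4-dihydro-2H-chromen-4-ol F6. Dess–Martin periodinane oxidation of the remaining alcohol should give (2R,3R)-3-[(tert-butyldimethylsilyl)oxy]-8-iodo-5,7-dimethoxy-2-[4-methoxy-3-(propan-2-yloxy)phenyl]-2,3-dihydro-4H-chromen-4-one F7. HF·pyridine in THF should then free the 3-OH to give 13.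

**Further compounds**

F1 | step 7 | racemic 1-[4-methoxy-3-(propan-2-yloxy)phenyl]prop-2-en-1-ol | COc1ccc(C(O)C=C)cc1OC(C)C
F2 | step 7 | (1S)-1-[4-methoxy-3-(propan-2-yloxy)phenyl]prop-2-en-1-ol | COc1ccc([C@@H](O)C=C)cc1OC(C)C
F3 | step 7 | (1R)-1-[4-methoxy-3-(propan-2-yloxy)phenyl]prop-2-en-1-yl acetate | COc1ccc([C@H](OC(C)=O)C=C)cc1OC(C)C
F4 | step 7 | methyl (1S)-1-[4-methoxy-3-(propan-2-yloxy)phenyl]prop-2-en-1-yl carbonate | COc1ccc([C@@H](OC(=O)OC)C=C)cc1OC(C)C
F5 | step 12 | (2R,3R)-3,5-dihydroxy-2-(3-hydroxy-4-methoxyphenyl)-7-methoxy-8-(prop-2-en-1-yl)-2,3-dihydro-4H-chromen-4-one | COc1ccc([C@H]2Oc3c(CC=C)c(OC)cc(O)c3C(=O)[C@@H]2O)cc1O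
F6 | step 10 | (2R,3S,4S)-3-[(tert-butyldimethylsilyl)oxy]-8-iodo-5,7-dimethoxy-2-[4-methoxy-3-(propan-2-yloxy)phenyl]-3,4-dihydro-2H-chromen-4-ol | COc1ccc([C@H]2Oc3c(I)c(OC)cc(OC)c3[C@H](O)[C@@H]2O[Si](C)(C)C(C)(C)C)cc1OC(C)C
F7 | step 10 | (2R,3R)-3-[(tert-butyldimethylsilyl)oxy]-8-iodo-5,7-dimethoxy-2-[4-methoxy-3-(propan-2-yloxy)phenyl]-2,3-dihydro-4H-chromen-4-one | COc1ccc([C@H]2Oc3c(I)c(OC)cc(OC)c3C(=O)[C@@H]2O[Si](C)(C)C(C)(C)C)cc1OC(C)C
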